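## The problem

The target joins two isoflavan units. The first chroman (benzo ring A with a 7-hydroxyl; unprimed locants) carries a 2-hydroxy-4,5-dimethoxyphenyl group (ring B) on C3 and a 1,2,4,5-tetrasubstituted benzene (ring D) on C4. Ring D has its methoxy group ortho and its hydroxyl para to the C4 bond, and next to that hydroxyl it is bonded to C3′ of a second chroman (benzo ring E with a 7′-hydroxyl; primed locants) whose C4′ is a plain methylene. There are three stereocentres: C3 (R) and C4 (S), trans to each other, and C3′ (R). C3 and C4 are neighbours, so one can set the other and the trans arrangement is also the more stable one. C3′ is insulated from them by ring D, so absolute configuration has to be introduced twice. The four phenols sit on very electron-rich rings and C4–H is doubly benzylic between donor rings, so the phenols should stay masked until a final neutral deprotection, and oxidants and hot acid are excluded late. The opening is the three-carbon unit of the second chroman: C3′ lies between the aryl ether methylene C2′ (on O1′) and the benzylic methylene C4′ (on C4a′), which is the O–CH2–CH–CH2 pattern of glycidol. If ring D is first attached to the terminal carbon and then shifts to the central carbon while ring E closes on the carbon it leaves, the epoxide stereocentre becomes C3′ by a single inversion. The ring D carbon para to its phenol, where the first chroman is attached later, can be held by bromine through that step.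

## Retrosynthesis

**Target 24 to tetrabenzyl ether 23.** The four phenolic O–H bonds are traced back to benzyl ethers. Benzyl is preferred to methyl, silyl or acetal groups because the three methoxy groups must stay and because the ethers tolerate the organometallic and acid steps. All four fall in one neutral hydrogenolysis. 23 has the full skeleton but no free phenol.

**23 to acetal 22 to benzhydrol 20 and enol ether 16.** After C2 is raised to the acetal level (22), the bonds O1–C2 and C3–C4 of the first chroman are cut. This is the retron of an oxa-Diels–Alder reaction between ortho-quinone methide 21, released from 20, and the (E) enol ether 16. The neighbouring cut at C4–ring D (Friedel–Crafts reaction of an isoflavan-4-yl cation) would need a second enantiopure isoflavan and could control C4 only through C3. A cut at C3–ring B alone leaves C4 and the pyran ring to be handled separately. The chosen cut removes ring B, both stereocentres and the pyran ring together and leaves ring B as an achiral alkene. The forward step must give the trans isomer and must be catalyst-controlled, because C3′ is too remote to help.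

**20 to bromide 11 and aldehyde 17.** The bond between ring D and the carbinol carbon (the future C4) is cut, giving aryllithium 18 and the salicylaldehyde 17, used as its phenoxide 19. This requires a bromine on ring D para to its protected phenol and reduces the problem to a monomeric isoflavan. The addition needs no stereocontrol because the carbinol centre is erased when 21 forms.

**11 to alcohol 8 (key disconnection).** In 11 the bonds C3′–ring D and C4′–C4a′ are cut and ring D is reconnected to C4′. This leads, through phenonium ion 10 and triflate 9, to the acyclic (R) alcohol 8. The usual isoflavan cuts are O1′–C2′ (ether closure after an auxiliary-controlled benzylation) and the C3′–H/C4′–H pair (asymmetric hydrogenation of an isoflavene). The first costs attachment, removal and reduction of an auxiliary; the second costs a chromene synthesis and a precious-metal catalyst. The phenonium cut makes two skeletal bonds, the ring and the stereocentre in one operation from a precursor whose single stereocentre is bought. The forward reaction requires three things: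
- ring D must bridge before anything else attacks the activated carbinol carbon;
- the bridged ion must open at CH2 in the six-membered mode;
- bromine must keep the free para position of ring D out of the reaction.

**8 to aryl iodide 6 and epoxide 3; 3 to phenol 1 and nosylate 2; 6 to phenols 5 and 4.** Cutting the ring D–CH2 bond gives arylmagnesium 7 (from 6) and glycidyl ether 3, joined by epoxide opening at the terminal carbon, which leaves the stereocentre alone. 3 is cut at its aryl ether bond to 1 and the chiral-pool nosylate 2. 6 goes back through phenol 5 to 4. Iodine is needed beside bromine so that only one halogen is exchanged for magnesium.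

**16 to bromide 14 and boronate 15; 14 to ether 13 and phenol 12.** The aryl–vinyl bond is cut to 14 and the (E)-alkenyl boronate 15. A Wittig route from the corresponding aldehyde is one step shorter but gives both alkene isomers, and the geometry of 16 matters for the trans outcome. 14 comes from 12 by benzylation (13) and bromination.

## Roads not taken

**Alternative 1:** Conjunctive cross-coupling.
- **Cut:** C3–ring B and C4–C4a of the first chroman, with O1–C2 closed later.
- **Forward key step:** The ring B aryllithium A2 would add to boron of the (E)-alkenyl pinacol boronate A1, which carries ring D and the finished second chroman. The arylpalladium species formed from the ring A triflate A3, under palladium catalysis with a chiral diphosphine, would add to the alkene and induce the 1,2-shift of ring B from boron to carbon. The product is the 1,2,2-triarylethyl boronate A4.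
- **Merits:** The two C–C bonds add anti across an alkene of fixed geometry, so the relative configuration is stereospecific and one ligand sets both centres. On this point the road is stronger than the chosen one, whose cycloaddition must win diastereo- and enantiocontrol separately.
- **Weak points:** A β-aryl alkenyl boronate, an ortho-alkoxy migrating group and an ortho-substituted triflate make a very congested case. A4 must then be homologated by one carbon at a hindered secondary benzylic C–B bond, oxidised, freed of its acetal and closed to the pyran. That is four operations where the chosen plan needs one reduction.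
- **Comparison:** A1 would itself come from the bromide made in the chosen key step, so this road competes with steps 9–11, not with step 5. The chosen plan sets its shorter tail against the better stereochemical logic of A4.

**Alternative 2:** Quinone annulation.
- **Cut:** C3–ring B, with ring B drawn from 2-methoxy-1,4-benzoquinone A6 and the C4–H bond made last.
- **Forward key step:** The 4-aryl-2H-chromene A5 would attack the quinone, held on a titanium Lewis acid bearing a chiral diol, through C3. The tertiary, doubly benzylic C4 cation is then captured by the quinone oxygen, giving the cis-fused benzofurochromene A7 with a free ring B phenol.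
- **Merits:** Ring B arrives with its full oxygen pattern from a cheap quinone. Ring D is already trans to ring B in A7, because the new C4–O bond is tied cis to ring B. For ring B this is more convergent than the three-step preparation of the enol ether in the chosen plan.
- **Weak points:** The phenol of A7 must be methylated. The tertiary C4–O bond must then be cleaved reductively with retention while four benzyl ethers survive. Styrene-type partners in such annulations can also give cyclobutane or bridged adducts. Absolute control by a chiral titanium complex is less dependable than Brønsted acid control of a quinone methide.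
- **Comparison:** A5 again derives from the bromide of the chosen key step. The chosen plan offers a first chroman formed at the correct oxidation level, with C4–H in place from the start.

**Alternative 3:** Carbon insertion into a benzofuran.
- **Cut:** C3 of the first chroman is removed together with ring B as a carbene, leaving the 3-arylbenzofuran A8.
- **Forward key step:** Irradiation of the aryl chlorodiazirine A9 would release a chlorocarbene that adds to the 2,3-bond of A8. The cyclopropane opens with loss of chloride and the furan grows into the 3,4-diarylchromenylium chloride A10.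
- **Merits:** The whole carbon skeleton is assembled in one step from two flat, accessible aromatics, with no doubt about which aryl group sits where. This is shorter than steps 9 and 10 of the chosen plan.
- **Weak points:** A10 has no stereocentre in the first chroman. Both must be created by reducing a tetrasubstituted, fully conjugated cation. Hydride addition at C2 followed by hydrogenation of the 3,4-double bond adds the two hydrogens cis, which is the wrong relative configuration, and no later step can epimerise C3 or C4. The insertion is better established for indoles and pyrroles than for electron-rich benzofurans.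
- **Comparison:** This road would add two unproven steps to the one in the chosen plan, which derives the trans relationship from alkene and methide geometry.

Key step: step 5

Assumption 1: the facial preference of the phosphoric acid in step 10 cannot be read from the structures alone; whichever enantiomer of the acid leads to (3R,4S) is taken.
Assumption 2: 20 (carbinol carbon), 22 (C2) and 10 (spiro carbon) are carried as mixtures at the centres named; each of these centres disappears in the transformation that follows.

## Route

Step 1
Reactants: 1 3-(benzyloxy)phenol; 2 (R)-glycidyl 3-nitrobenzenesulfonate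
Product: 3 (R)-2-{[3-(benzyloxy)phenoxy]methyl}oxirane
Conditions: Cs2CO3, DMF, 25 °C
Reagents that add atoms: none
Why: Williamson-type SN2 displacement of the nosylate at the primary carbon by the phenoxide; direct displacement, not epoxide opening and reclosure, is the established course with this sulfonate, so the stereocentre is untouched and stays (R).

Step 2
Reactants: 4 4-bromo-3-methoxyphenol
Product: 5 4-bromo-2-iodo-5-methoxyphenol
Conditions: N-iodosuccinimide, cat. CF3CO2H, MeCN, 0 → 25 °C
Reagents that add atoms: N-iodosuccinimide, O=C1CCC(=O)N1I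
Why: Electrophilic aromatic iodination of a phenol; the para position is blocked by bromine, and the ortho carbon that is also para to the methoxy group is more activated and less hindered than the carbon between the two oxygens.

Step 3
Reactants: 5 4-bromo-2-iodo-5-methoxyphenol
Product: 6 1-(benzyloxy)-4-bromo-2-iodo-5-methoxybenzene
Conditions: BnBr, K2CO3, DMF, 25 °C
Reagents that add atoms: benzyl bromide, BrCc1ccccc1
Why: Williamson O-benzylation of the phenoxide.

Step 4
Reactants: 6 1-(benzyloxy)-4-bromo-2-iodo-5-methoxybenzene; 3 (R)-2-{[3-(benzyloxy)phenoxy]methyl}oxirane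
Product: 8 (R)-1-[2-(benzyloxy)-5-bromo-4-methoxyphenyl]-3-[3-(benzyloxy)phenoxy]propan-2-ol, via arylmagnesium chloride 7 (not isolated)
Conditions: i-PrMgCl·LiCl, THF, −30 °C; then CuI (10 mol %), 3, −30 → 0 °C
Reagents that add atoms: none
Why: Iodine–magnesium exchange is much faster at C–I (ortho to the chelating benzyloxy group) than at C–Br; the aryl Grignard then opens the terminal epoxide at CH2 under CuI catalysis (copper-catalysed epoxide opening), which leaves the stereocentre untouched and gives the (R) alcohol.

Step 5
Reactants: 8 (R)-1-[2-(benzyloxy)-5-bromo-4-methoxyphenyl]-3-[3-(benzyloxy)phenoxy]propan-2-ol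
Product: 11 (R)-7-(benzyloxy)-3-[2-(benzyloxy)-5-bromo-4-methoxyphenyl]chroman, via secondary triflate 9 (not isolated), via spirocyclopropane phenonium triflate 10 (not isolated)
Conditions: Tf2O, 2,6-di-tert-butyl-4-methylpyridine, CH2Cl2, −78 → 0 °C
Reagents that add atoms: none
Why: Proposed new method: triflation at −78 °C gives 9, whose C–O bond is displaced from the rear by the ipso carbon of the 2-benzyloxy-4-methoxyphenyl ring (3-exo-tet, aryl participation) to give the spirocyclopropane arenium ion 10 with inversion at the former carbinol carbon; the closest known reaction types are the anchimerically assisted substitutions of β-arylalkyl sulfonates and the acid-promoted 6-endo Friedel–Crafts closure of aryl glycidyl ethers to chroman-3-ols. The tethered 3-(benzyloxy)phenoxy ring then attacks the primary cyclopropane carbon through its carbon para to the benzyloxy group, a 6-endo-tet opening of the three-membered ring that forms C4′–C4a′ and closes the pyran while the migrated aryl group stays on C3′. C3′ is the only new stereocentre and is fixed by the inversion of the first displacement, so the (R) alcohol should give the (R) chroman; the second displacement occurs at CH2 and does not touch it. The step needs opening at CH2 instead of five-membered closure at the secondary carbon: the β-aryloxy group withdraws charge from that carbon and the short tether reaches its rear side poorly, as in the glycidyl ether cyclisations. It also needs aryl bridging to outrun direct attack on the triflate, which the ortho and para alkoxy groups on the migrating ring should secure. Bromine occupies the most nucleophilic carbon of the migrating ring and keeps it out of Friedel–Crafts chemistry. The hindered pyridine takes up both equivalents of acid without attacking the triflate.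

Step 6
Reactants: 12 3,4-dimethoxyphenol
Product: 13 4-(benzyloxy)-1,2-dimethoxybenzene
Conditions: BnBr, K2CO3, DMF, 25 °C
Reagents that add atoms: benzyl bromide, BrCc1ccccc1
Why: Williamson O-benzylation of the phenoxide.

Step 7
Reactants: 13 4-(benzyloxy)-1,2-dimethoxybenzene
Product: 14 1-(benzyloxy)-2-bromo-4,5-dimethoxybenzene
Conditions: N-bromosuccinimide, MeCN, 0 °C
Reagents that add atoms: N-bromosuccinimide, O=C1CCC(=O)N1Br
Why: Electrophilic aromatic bromination at the only ring carbon that is ortho to one oxygen and para to another without being flanked by two substituents.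

Step 8
Reactants: 14 1-(benzyloxy)-2-bromo-4,5-dimethoxybenzene; 15 (E)-2-(2-ethoxyvinyl)-4,4,5,5-tetramethyl-1,3,2-dioxaborolane
Product: 16 (E)-1-(benzyloxy)-2-(2-ethoxyvinyl)-4,5-dimethoxybenzene
Conditions: PdCl2(dppf) (5 mol %), K3PO4, 1,4-dioxane/H2O, 80 °C
Reagents that add atoms: none
Why: Suzuki–Miyaura coupling of an aryl bromide with an alkenyl pinacol boronate; transmetalation and reductive elimination retain the alkene geometry, so the enol ether is obtained as the (E) isomer.

Step 9
Reactants: 11 (R)-7-(benzyloxy)-3-[2-(benzyloxy)-5-bromo-4-methoxyphenyl]chroman; 17 4-(benzyloxy)-2-hydroxybenzaldehyde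
Product: 20 5-(benzyloxy)-2-[{4-(benzyloxy)-5-[(3R)-7-(benzyloxy)chroman-3-yl]-2-methoxyphenyl}(hydroxy)methyl]phenol, via aryllithium 18 (not isolated), via sodium phenoxide 19 (not isolated)
Conditions: n-BuLi, THF, −78 °C; then 19 (from 17, NaH, THF, 0 °C), −78 → 0 °C
Reagents that add atoms: none
Why: Bromine–lithium exchange followed by 1,2-addition of the aryllithium to the aldehyde; the phenol of 17 is deprotonated first so that the advanced aryllithium is not spent as a base. The carbinol centre forms without control, which is immaterial because it becomes trigonal in step 10.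

Step 10
Reactants: 20 5-(benzyloxy)-2-[{4-(benzyloxy)-5-[(3R)-7-(benzyloxy)chroman-3-yl]-2-methoxyphenyl}(hydroxy)methyl]phenol; 16 (E)-1-(benzyloxy)-2-(2-ethoxyvinyl)-4,5-dimethoxybenzene
Product: 22 (3R,4S)-7-(benzyloxy)-3-[2-(benzyloxy)-4,5-dimethoxyphenyl]-4-{4-(benzyloxy)-5-[(3R)-7-(benzyloxy)chroman-3-yl]-2-methoxyphenyl}-2-ethoxychroman, via ortho-quinone methide 21 (not isolated)
Conditions: TRIP (10 mol %, using the enantiomer that gives 22), 3 Å MS, CH2Cl2, −20 → 25 °C
Reagents that add atoms: none
Why: Chiral phosphoric acid-catalysed inverse-electron-demand oxa-Diels–Alder reaction of an ortho-quinone methide generated by dehydration of an ortho-hydroxybenzhydrol; donor groups para to the methide carbon on both rings make the ionisation easy. The (E) methide and the (E) enol ether in an alkoxy-endo approach place ring B and ring D trans, and the hydrogen-bonded acid shields one face of the methide so that C4 should form as (S) and C3 as (R).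

Step 11
Reactants: 22 (3R,4S)-7-(benzyloxy)-3-[2-(benzyloxy)-4,5-dimethoxyphenyl]-4-{4-(benzyloxy)-5-[(3R)-7-(benzyloxy)chroman-3-yl]-2-methoxyphenyl}-2-ethoxychroman
Product: 23 (3R,4S)-7-(benzyloxy)-3-[2-(benzyloxy)-4,5-dimethoxyphenyl]-4-{4-(benzyloxy)-5-[(3R)-7-(benzyloxy)chroman-3-yl]-2-methoxyphenyl}chroman
Conditions: Et3SiH, BF3·OEt2, CH2Cl2, −78 → −20 °C
Reagents that add atoms: none
Why: Ionic hydrogenation of a cyclic O,O-acetal: BF3·OEt2 ionises C2–OEt to the oxocarbenium ion and Et3SiH delivers hydride to C2, which becomes CH2. C3 and C4 are spectators, and any equilibration of C3 through the enol ether would return to the trans arrangement dictated by C4.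

Step 12
Reactants: 23 (3R,4S)-7-(benzyloxy)-3-[2-(benzyloxy)-4,5-dimethoxyphenyl]-4-{4-(benzyloxy)-5-[(3R)-7-(benzyloxy)chroman-3-yl]-2-methoxyphenyl}chroman
Product: 24 (3R,4S)-3-(2-hydroxy-4,5-dimethoxyphenyl)-4-{4-hydroxy-5-[(3R)-7-hydroxychroman-3-yl]-2-methoxyphenyl}chroman-7-ol
Conditions: H2 (1 atm), Pd/C, THF/MeOH, 25 °C
Reagents that add atoms: none
Why: Hydrogenolysis of four aryl benzyl ethers over Pd/C; the skeleton holds no benzylic C–O or carbon–halogen bond, so only the protecting groups are cleaved and no stereocentre is touched.

## Compound list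

1 | 3-(benzyloxy)phenol | Oc1cccc(OCc2ccccc2)c1 | starting material
2 | (R)-glycidyl 3-nitrobenzenesulfonate | O=S(=O)(OC[C@H]1CO1)c1cccc([N+](=O)[O-])c1 | starting material
3 | (R)-2-{[3-(benzyloxy)phenoxy]methyl}oxirane | c1ccc(cc1)COc1cccc(OC[C@H]2CO2)c1 | intermediate
4 | 4-bromo-3-methoxyphenol | COc1cc(O)ccc1Br | starting material
5 | 4-bromo-2-iodo-5-methoxyphenol | COc1cc(O)c(I)cc1Br | intermediate
6 | 1-(benzyloxy)-4-bromo-2-iodo-5-methoxybenzene | COc1cc(OCc2ccccc2)c(I)cc1Br | intermediate
7 | [2-(benzyloxy)-5-bromo-4-methoxyphenyl]magnesium chloride | COc1cc(OCc2ccccc2)c([Mg]Cl)cc1Br | intermediate (not isolated)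
8 | (R)-1-[2-(benzyloxy)-5-bromo-4-methoxyphenyl]-3-[3-(benzyloxy)phenoxy]propan-2-ol | COc1cc(OCc2ccccc2)c(C[C@@H](O)COc2cccc(OCc3ccccc3)c2)cc1Br | intermediate
9 | (R)-1-[2-(benzyloxy)-5-bromo-4-methoxyphenyl]-3-[3-(benzyloxy)phenoxy]propan-2-yl trifluoromethanesulfonate | COc1cc(OCc2ccccc2)c(C[C@@H](OS(=O)(=O)C(F)(F)F)COc2cccc(OCc3ccccc3)c2)cc1Br | intermediate (not isolated)
10 | 4-(benzyloxy)-1-{[3-(benzyloxy)phenoxy]methyl}-7-bromo-6-methoxyspiro[2.5]octa-4,7-dien-6-ylium trifluoromethanesulfonate (phenonium ion, drawn as its O-methyl oxocarbenium form; cyclopropane CH inverted relative to the carbinol carbon of 8; spiro carbon either configuration) | [O-]S(=O)(=O)C(F)(F)F.c1ccc(cc1)COc1cccc(OC[C@@H]2CC23C(OCc4ccccc4)=CC(=[O+]C)C(Br)=C3)c1 | intermediate (not isolated)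
11 | (R)-7-(benzyloxy)-3-[2-(benzyloxy)-5-bromo-4-methoxyphenyl]chroman | COc1cc(OCc2ccccc2)c([C@@H]2COc3cc(OCc4ccccc4)ccc3C2)cc1Br | intermediate
12 | 3,4-dimethoxyphenol | COc1ccc(O)cc1OC | starting material
13 | 4-(benzyloxy)-1,2-dimethoxybenzene | COc1ccc(OCc2ccccc2)cc1OC | intermediate
14 | 1-(benzyloxy)-2-bromo-4,5-dimethoxybenzene | COc1cc(Br)c(OCc2ccccc2)cc1OC | intermediate
15 | (E)-2-(2-ethoxyvinyl)-4,4,5,5-tetramethyl-1,3,2-dioxaborolane | CCO/C=C/B1OC(C)(C)C(C)(C)O1 | starting material
16 | (E)-1-(benzyloxy)-2-(2-ethoxyvinyl)-4,5-dimethoxybenzene | CCO/C=C/c1cc(OC)c(OC)cc1OCc1ccccc1 | intermediate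
17 | 4-(benzyloxy)-2-hydroxybenzaldehyde | O=Cc1ccc(OCc2ccccc2)cc1O | starting material
18 | {4-(benzyloxy)-5-[(3R)-7-(benzyloxy)chroman-3-yl]-2-methoxyphenyl}lithium | COc1cc(OCc2ccccc2)c([C@@H]2COc3cc(OCc4ccccc4)ccc3C2)cc1[Li] | intermediate (not isolated)
19 | sodium 5-(benzyloxy)-2-formylphenolate | [Na+].[O-]c1cc(OCc2ccccc2)ccc1C=O | intermediate (not isolated)
20 | 5-(benzyloxy)-2-[{4-(benzyloxy)-5-[(3R)-7-(benzyloxy)chroman-3-yl]-2-methoxyphenyl}(hydroxy)methyl]phenol (both carbinol epimers) | COc1cc(OCc2ccccc2)c([C@@H]3COc4cc(OCc5ccccc5)ccc4C3)cc1C(O)c1ccc(OCc2ccccc2)cc1O | intermediate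
21 | (E)-3-(benzyloxy)-6-{4-(benzyloxy)-5-[(3R)-7-(benzyloxy)chroman-3-yl]-2-methoxybenzylidene}cyclohexa-2,4-dien-1-one | O=C1C=C(OCc2ccccc2)C=C/C1=C\c1cc([C@@H]3COc4cc(OCc5ccccc5)ccc4C3)c(OCc2ccccc2)cc1OC | intermediate (not isolated)
22 | (3R,4S)-7-(benzyloxy)-3-[2-(benzyloxy)-4,5-dimethoxyphenyl]-4-{4-(benzyloxy)-5-[(3R)-7-(benzyloxy)chroman-3-yl]-2-methoxyphenyl}-2-ethoxychroman (C2 anomers) | COc1cc(OCc2ccccc2)c([C@@H]2C(OCC)Oc3cc(OCc4ccccc4)ccc3[C@H]2c2cc([C@@H]3COc4cc(OCc5ccccc5)ccc4C3)c(OCc3ccccc3)cc2OC)cc1OC | intermediate
23 | (3R,4S)-7-(benzyloxy)-3-[2-(benzyloxy)-4,5-dimethoxyphenyl]-4-{4-(benzyloxy)-5-[(3R)-7-(benzyloxy)chroman-3-yl]-2-methoxyphenyl}chroman | COc1cc(OCc2ccccc2)c([C@@H]2COc3cc(OCc4ccccc4)ccc3[C@H]2c2cc([C@@H]3COc4cc(OCc5ccccc5)ccc4C3)c(OCc3ccccc3)cc2OC)cc1OC | intermediate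
24 | (3R,4S)-3-(2-hydroxy-4,5-dimethoxyphenyl)-4-{4-hydroxy-5-[(3R)-7-hydroxychroman-3-yl]-2-methoxyphenyl}chroman-7-ol | COc1cc(O)c([C@@H]2COc3cc(O)ccc3[C@H]2c2cc([C@@H]3COc4cc(O)ccc4C3)c(O)cc2OC)cc1OC | target

## Step count and risks

Total: 12 steps. Longest linear sequence: 8 steps (4 → 5 → 6 → 8 → 11 → 20 → 22 → 23 → 24; steps 2, 3, 4, 5, 9, 10, 11, 12).

**Step 5 (key step, proposed new method).** Three processes are most likely to interfere:
- Five-membered closure at the secondary carbon, either by direct Friedel–Crafts attack of ring E on the triflate before ring D bridges, or by opening of the phenonium ion at its secondary carbon.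
- Capture of the triflate carbon by the ortho benzyloxy oxygen of ring D, which would be followed by loss of the benzyl group.
- Attack of ring E through its carbon between the two oxygens, or proton loss from the bridged ion.

All of these stem from the number of nucleophilic sites near one cationic centre.

Fallback, from 3 and 6, returning at 11: Epoxide 3 is cyclised by the known Lewis acid-promoted 6-endo epoxy-arene Friedel–Crafts reaction (BF3·OEt2, CH2Cl2) to (R)-7-(benzyloxy)chroman-3-ol F1. Oxidation with Dess–Martin periodinane gives 7-(benzyloxy)chroman-3-one F2. The arylmagnesium 7, made from 6 as in step 4, adds to F2 in the presence of CeCl3 to give 7-(benzyloxy)-3-[2-(benzyloxy)-5-bromo-4-methoxyphenyl]chroman-3-ol F3. Dehydration with TsOH in toluene gives 7-(benzyloxy)-3-[2-(benzyloxy)-5-bromo-4-methoxyphenyl]-2H-chromene F4. Asymmetric hydrogenation of F4 with a chiral iridium phosphine–oxazoline complex of the type [Ir(cod)(L*)]BArF sets C3′ and gives 11. The chiral-pool centre is given up and the catalyst takes over its role.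

**Step 10.** Three processes are likely to interfere:
- Acid-catalysed hydrolysis of the enol ether by the water released on dehydration.
- Self-condensation of the very electron-rich benzhydrol through attack of one molecule on the methide of another.
- Insufficient facial discrimination by the acid on a methide whose two aryl flanks are both large, so that the (3S,4R) trans isomer forms as well.

Fallback, from 20 and 16, returning at 23: Enol ether 16 is hydrolysed (aq. HCl, THF) to 2-[2-(benzyloxy)-4,5-dimethoxyphenyl]acetaldehyde F5. Benzhydrol 20 is converted with sodium 4-methylbenzenesulfinate in aqueous formic acid to the benzylic sulfone 5-(benzyloxy)-2-[{4-(benzyloxy)-5-[(3R)-7-(benzyloxy)chroman-3-yl]-2-methoxyphenyl}(tosyl)methyl]phenol F6. With NaHCO3 and a diphenylprolinol trimethylsilyl ether, F6 releases the same methide and the enamine of F5 adds to it (amine-catalysed Michael addition and hemiacetalisation). This gives the trans lactol (3R,4S)-7-(benzyloxy)-3-[2-(benzyloxy)-4,5-dimethoxyphenyl]-4-{4-(benzyloxy)-5-[(3R)-7-(benzyloxy)chroman-3-yl]-2-methoxyphenyl}chroman-2-ol F7. Et3SiH and BF3·OEt2 reduce F7 to 23.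

**Step 11.** The cation at C2 lies next to C3–H. Three processes are likely to interfere:
- Proton loss to the 4H-chromene and return, which can erode C3.
- Capture of the cation by the ortho benzyloxy oxygen of ring B, with loss of benzyl.
- Onset of benzyl ether cleavage on the electron-rich rings by the Lewis acid if hydride transfer is slow.

Fallback, from 22, returning at 23: Acetal 22 is hydrolysed with dilute aqueous acid in THF to the lactol (3R,4S)-7-(benzyloxy)-3-[2-(benzyloxy)-4,5-dimethoxyphenyl]-4-{4-(benzyloxy)-5-[(3R)-7-(benzyloxy)chroman-3-yl]-2-methoxyphenyl}chroman-2-ol F7. Cold NaBH4 reduces F7 to the ring-opened phenol alcohol (2R,3S)-2-[2-(benzyloxy)-4,5-dimethoxyphenyl]-3-[4-(benzyloxy)-2-hydroxyphenyl]-3-{4-(benzyloxy)-5-[(3R)-7-(benzyloxy)chroman-3-yl]-2-methoxyphenyl}propan-1-ol F8. A Mitsunobu etherification (PPh3, diisopropyl azodicarboxylate) closes the pyran again and gives 23 without a cation at C2.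

**Step 9.** The phenoxide-bearing aldehyde is a weak electrophile, because the oxygen anion donates into the carbonyl group, and it dissolves poorly in THF. Addition may therefore be slow and the aryllithium may be lost by proton transfer. The product also ionises easily on acidic supports during isolation.

Fallback, from 11, returning at 20: The roles of the partners are exchanged. Aryllithium 18 from 11 is quenched with N,N-dimethylformamide to give 4-(benzyloxy)-5-[(3R)-7-(benzyloxy)chroman-3-yl]-2-methoxybenzaldehyde F9. Purchased 5-(benzyloxy)-2-bromophenol F10 is treated with two equivalents of n-BuLi to give lithium 5-(benzyloxy)-2-lithiophenolate F11. F11 adds to the unhindered, non-phenolic aldehyde F9 and gives 20 after aqueous work-up.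

## Further compounds

F1 | step 5 | (R)-7-(benzyloxy)chroman-3-ol | O[C@H]1COc2cc(OCc3ccccc3)ccc2C1
F2 | step 5 | 7-(benzyloxy)chroman-3-one | O=C1COc2cc(OCc3ccccc3)ccc2C1
F3 | step 5 | 7-(benzyloxy)-3-[2-(benzyloxy)-5-bromo-4-methoxyphenyl]chroman-3-ol (racemic) | COc1cc(OCc2ccccc2)c(C2(O)COc3cc(OCc4ccccc4)ccc3C2)cc1Br
F4 | step 5 | 7-(benzyloxy)-3-[2-(benzyloxy)-5-bromo-4-methoxyphenyl]-2H-chromene | COc1cc(OCc2ccccc2)c(C2=Cc3ccc(OCc4ccccc4)cc3OC2)cc1Br
F5 | step 10 | 2-[2-(benzyloxy)-4,5-dimethoxyphenyl]acetaldehyde | COc1cc(CC=O)c(OCc2ccccc2)cc1OC
F6 | step 10 | 5-(benzyloxy)-2-[{4-(benzyloxy)-5-[(3R)-7-(benzyloxy)chroman-3-yl]-2-methoxyphenyl}(tosyl)methyl]phenol (both epimers at the sulfonyl carbon) | COc1cc(OCc2ccccc2)c([C@@H]3COc4cc(OCc5ccccc5)ccc4C3)cc1C(c1ccc(OCc2ccccc2)cc1O)S(=O)(=O)c1ccc(C)cc1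
F7 | step 10 | (3R,4S)-7-(benzyloxy)-3-[2-(benzyloxy)-4,5-dimethoxyphenyl]-4-{4-(benzyloxy)-5-[(3R)-7-(benzyloxy)chroman-3-yl]-2-methoxyphenyl}chroman-2-ol (C2 anomers) | COc1cc(OCc2ccccc2)c([C@@H]2C(O)Oc3cc(OCc4ccccc4)ccc3[C@H]2c2cc([C@@H]3COc4cc(OCc5ccccc5)ccc4C3)c(OCc3ccccc3)cc2OC)cc1OC
F8 | step 11 | (2R,3S)-2-[2-(benzyloxy)-4,5-dimethoxyphenyl]-3-[4-(benzyloxy)-2-hydroxyphenyl]-3-{4-(benzyloxy)-5-[(3R)-7-(benzyloxy)chroman-3-yl]-2-methoxyphenyl}propan-1-ol | COc1cc(OCc2ccccc2)c([C@H](CO)[C@@H](c2ccc(OCc3ccccc3)cc2O)c2cc([C@@H]3COc4cc(OCc5ccccc5)ccc4C3)c(OCc3ccccc3)cc2OC)cc1OC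
F9 | step 9 | 4-(benzyloxy)-5-[(3R)-7-(benzyloxy)chroman-3-yl]-2-methoxybenzaldehyde | COc1cc(OCc2ccccc2)c([C@@H]2COc3cc(OCc4ccccc4)ccc3C2)cc1C=O
F10 | step 9 | 5-(benzyloxy)-2-bromophenol (purchased) | Oc1cc(OCc2ccccc2)ccc1Br
F11 | step 9 | lithium 5-(benzyloxy)-2-lithiophenolate | [Li]Oc1cc(OCc2ccccc2)ccc1[Li]
A1 | alternative 1 | (E)-2-{4-(benzyloxy)-5-[(3R)-7-(benzyloxy)chroman-3-yl]-2-methoxystyryl}-4,4,5,5-tetramethyl-1,3,2-dioxaborolane | COc1cc(OCc2ccccc2)c([C@@H]2COc3cc(OCc4ccccc4)ccc3C2)cc1/C=C/B1OC(C)(C)C(C)(C)O1
A2 | alternative 1 | [2-(benzyloxy)-4,5-dimethoxyphenyl]lithium | COc1cc([Li])c(OCc2ccccc2)cc1OC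
A3 | alternative 1 | 4-(benzyloxy)-2-(methoxymethoxy)phenyl trifluoromethanesulfonate | COCOc1cc(OCc2ccccc2)ccc1OS(=O)(=O)C(F)(F)F
A4 | alternative 1 | 1,2,2-triarylethyl pinacol boronate with both stereocentres of the first chroman set | COc1cc(OCc5ccccc5)c([C@@H]([C@@H](c2ccc(OCc5ccccc5)cc2OCOC)c2cc([C@@H]3COc4cc(OCc5ccccc5)ccc4C3)c(OCc5ccccc5)cc2OC)B2OC(C)(C)C(C)(C)O2)cc1OC
A5 | alternative 2 | 7-(benzyloxy)-4-{4-(benzyloxy)-5-[(3R)-7-(benzyloxy)chroman-3-yl]-2-methoxyphenyl}-2H-chromene | COc1cc(OCc2ccccc2)c([C@@H]2COc3cc(OCc4ccccc4)ccc3C2)cc1C1=CCOc2cc(OCc3ccccc3)ccc21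
A6 | alternative 2 | 2-methoxy-1,4-benzoquinone | COC1=CC(=O)C=CC1=O
A7 | alternative 2 | cis-fused benzofurochromene adduct with the C4 aryl group and a free ring B phenol | COc1cc2c(cc1O)[C@@H]1COc3cc(OCc4ccccc4)ccc3[C@]1(c1cc([C@@H]3COc4cc(OCc5ccccc5)ccc4C3)c(OCc5ccccc5)cc1OC)O2
A8 | alternative 3 | 6-(benzyloxy)-3-{4-(benzyloxy)-5-[(3R)-7-(benzyloxy)chroman-3-yl]-2-methoxyphenyl}benzofuran | COc1cc(OCc2ccccc2)c([C@@H]2COc3cc(OCc4ccccc4)ccc3C2)cc1-c1coc2cc(OCc3ccccc3)ccc12
A9 | alternative 3 | 3-[2-(benzyloxy)-4,5-dimethoxyphenyl]-3-chloro-3H-diazirine | COc1cc(OCc2ccccc2)c(C2(Cl)N=N2)cc1OC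
A10 | alternative 3 | 7-(benzyloxy)-3-[2-(benzyloxy)-4,5-dimethoxyphenyl]-4-{4-(benzyloxy)-5-[(3R)-7-(benzyloxy)chroman-3-yl]-2-methoxyphenyl}chromenylium chloride | [Cl-].COc1cc(OCc2ccccc2)c(-c2c[o+]c3cc(OCc4ccccc4)ccc3c2-c2cc([C@@H]3COc4cc(OCc5ccccc5)ccc4C3)c(OCc5ccccc5)cc2OC)cc1OC
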